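## The problem

The target 31 is a 14-membered carbocycle. Ring atoms are numbered C1 (acetoxy carbon) to C14, and C15 is the carbinol carbon of the side chain on C6. Its only second ring is the 12,13-epoxide, so the task is one large ring carrying three trisubstituted units of fixed geometry: the E C2=C3 alkene, the Z C8=C9 alkene, and a cis epoxide that corresponds to a Z C12=C13 alkene. There are four stereocentres (1S, 6R, 12S, 13R). C1 is homoallylic to C12=C13 and can pass its configuration to the epoxide. C6 is five or more ring bonds from every other stereocentre, so it can neither control nor be controlled and must come from a chiral building block. The trisubstituted epoxide will not survive acids, aluminium hydrides or dissolving metals. The secondary allylic acetate ionises with zerovalent palladium and is cleaved by base. The tertiary alcohol invites elimination and, with a carbonyl group β to it, retro-aldol cleavage. Both Z alkenes are the less stable isomers in an open chain and need methods that cannot equilibrate them. The feature that opens the key step is the C3–C4 bond: it joins the sp2 carbon of the E alkene to an unbranched C4–C5 unit ending at C6. A vinyl group on C6 is therefore a latent C4 alkylborane, an E iodide at C3 carries the finished alkene, and joining them closes the ring without creating any stereo-element.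

## Retrosynthesis

**31 ⇒ 30 ⇒ 29 (no skeletal bond cut).** The acetate of 31 is added last to diol 30, which comes from the bis(triethylsilyl) ether 29. This keeps the base- and palladium-labile allylic acetate out of every earlier step. The forward reactions must remove both silyl groups in one operation and then acylate the secondary hydroxyl beside the tertiary one.

**29 ⇒ 27 (C3–C4, the ring bond).** Cutting C3–C4 gives the open-chain iodoalkene 27 with a vinyl group on C6. This cut is preferred to its neighbours for three reasons:
- Cutting C2=C3 would ask a ring-closing olefination to set an E-trisubstituted alkene inside a macrocycle.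
- Cutting C4–C5 needs an anion-stabilising group that must be removed afterwards.
- Cutting C1–C2 or C1–C14 would create the C1 stereocentre during ring closure.

At C3–C4 all four stereocentres and all alkene geometries are already present in 27, and the two reacting groups are inert to everything else in the chain. The forward reaction must hydroborate only the vinyl group, couple with retention at C3, and favour the ring over oligomers.

**27 ⇒ 26 ⇒ 25 (C3–I and C2–H).** The E iodoalkene is traced through alkenylboronate 26 to the methyl-capped alkyne 25 by a syn hydrometalation with the metal on C3. Hydrozirconation with Cp2Zr(H)Cl is the usual tool, but it does not reliably tell an internal alkyne from a monosubstituted alkene, and the vinyl group is already present. Copper-catalysed borylcupration reacts with the alkyne only, so the extra step is accepted. Precursor 25 is simpler in that the alkyne is inert to the epoxidation and sulfone chemistry before it.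

**25 ⇒ 24 ⇒ 23 (C12–O and C13–O).** The epoxide is removed to give the Z alkene of homoallylic alcohol 23, with the C1 hydroxyl as the directing group. Epoxidation is placed here because 23 has two trisubstituted alkenes and only the hydroxyl can single out C12=C13. It must also come before the alkyne becomes an alkene, since an allylic C2=C3 bond would be epoxidised first. The forward reaction must deliver oxygen syn to the C1–O bond. The silyl group of 25 is then put on 24.

**23 ⇒ 21 ⇒ 18 + 9 (C10–C11).** This bond lies between two allylic carbons and divides the chain into halves of similar size. It is formed by alkylating an α-sulfonyl carbanion, followed by reductive removal of the sulfone from 21. The sulfone is placed on C11 (fragment 18), not on C10. The π-allyl intermediate of the desulfonylation then has one secondary and one tertiary terminus, and hydride goes to the secondary one. A C10 sulfone would give a π-allyl unit with two similar termini and scramble the C8=C9 alkene. The partners are bromide 9 and hydroxy sulfone 18, each with one stereocentre and one Z alkene.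

**9 ⇒ 8 ⇒ 7 ⇒ 6 ⇒ 5 ⇒ 3 ⇒ 2 ⇒ 1 (C10–C5 of the target, the C1–C6 bond of the carvone ring).** Bromide 9 maps onto (S)-carvone 1:
- The ring stereocentre becomes C6.
- The isopropenyl group becomes the hydroxyisopropyl group by hydration.
- The ring-locked C3=C2(Me)–C1 unit becomes the Z C8=C9(Me)–C10 unit.

Cleaving α-ketol 5 between the ketone and the α′ carbon gives ester-aldehyde 6. Methylenation gives 7, and reduction and bromination give 9. No acyclic olefination could match the certainty of a Z alkene taken from a ring. The forward sequence must keep the aldehyde α-stereocentre of 6 intact.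

**18 ⇒ 17 ⇒ 16 ⇒ 14 + 15; 14 ⇒ 13 ⇒ 12 ⇒ 11 ⇒ 10 (C1–C2, then functional-group changes).** The C1 carbinol is set by asymmetric reduction of ynone 17, which is made from aldehyde 14 and 1-propynylmagnesium bromide 15. The Z C12=C13 alkene again comes from a ring: lactone 10 is reduced to Z diol 11, whose allylic end is turned into the sulfone (12, 13) and whose other end is oxidised to 14. A Wittig or sigmatropic route to this alkene would need a selectivity that the ring gives for free.

## Roads not taken

**Alternative 1:** The ring would be closed at C2≡C3 by ring-closing alkyne metathesis of two methyl-capped alkyne termini with Mo(≡CC6H4OMe)(OSiPh3)3, giving cycloalkyne A1 (C1 p-methoxybenzyl ether, C15 silyl ether, both Z alkenes).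
- Merits: this is one of the most dependable closures for 14-membered rings. It tolerates ethers, silyl ethers and trisubstituted alkenes, and it has none of the β-hydride or protodeboronation leaks of an alkylboron coupling. In reliability of the ring closure it is probably better than the chosen plan.
- Weak points: A1 lacks the C3 methyl group, the alkene geometry and the epoxide. Turning the ring alkyne into the E alkene needs a trans hydrometalation with the metal on C3, then methylation. The hydroxyl-directed aluminium hydrides that do this (NaAlH2(OCH2CH2OMe)2) open epoxides. The epoxide cannot be added afterwards, because the C1 hydroxyl would then direct the oxidant to the allylic C2=C3 bond. Ruthenium-catalysed trans-hydrostannation tolerates epoxides but puts tin on C2 next to a free hydroxyl.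
- Comparison: at least five steps with an ordering conflict would follow A1. The chosen plan sets against the stronger ring closure a C2=C3 unit that enters complete and only two steps after cyclisation.

**Alternative 2:** The ring would be closed at C4–C5 by a C5 α-sulfonyl carbanion (KN(SiMe3)2) displacing a C4 allylic bromide, giving macrocyclic sulfone A2 as C5 epimers.
- Merits: this is a classical, metal-free closure for 14-membered carbocycles. The E alkene, the epoxide and all four stereocentres are in place before it. In ring-closing efficiency it is probably the equal of the chosen plan or better.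
- Weak points: the carbanion sits beside C6 with its bulky silyloxyisopropyl group. The sulfone costs about three steps to install from the C5 aldehyde, where the chosen route needs one methylenation. It must then be removed from A2 by sodium amalgam or SmI2 in the presence of the epoxide and an allylic silyl ether. The allylic bromide can also react by SN2′.
- Comparison: the chosen plan sets against it a closure that leaves no auxiliary behind and exposes the epoxide only to mild base.

**Alternative 3:** The ring would be closed at C14–C1 by BF3·OEt2-promoted SE2′ attack of an α-silyl methallyl unit on a C1 ynal, shifting the alkene to C12=C13 and giving propargylic alcohol A3.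
- Merits: one step makes a ring bond and an alkene, the ynal cannot enolise, and the open chain is short. In step count up to the macrocycle it is the best of the four.
- Weak points: A3 is formed as C1 epimers. The Z geometry at C12=C13 would have to come from ring constraint, because anti SE2′ of α-substituted allylsilanes normally gives E alkenes. The C3 methyl group, the E alkene and the epoxide are all still missing, so the problems of Alternative 1 return with a C1 correction added.
- Comparison: the chosen plan is longer before ring closure but fixes every stereo-element in open-chain steps where each can be checked.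

Key step: step 21

Remark on the chemistry: lactone 10 (4-methyl-5,6-dihydro-2H-pyran-2-one, the dehydration product of mevalonolactone) is assumed to be a catalogue compound.

## Route

Step 1
Reactants: 1 (S)-(+)-carvone
Product: 2 (5S)-5-(2-hydroxypropan-2-yl)-2-methylcyclohex-2-en-1-one
Conditions: 50% aq. H2SO4, 0 °C
Reagents that add atoms: water, O
Why: Acid-catalysed Markovnikov hydration; the 1,1-disubstituted alkene protonates to a tertiary cation that water captures, the enone is inert at 0 °C and the stereocentre is not touched.

Step 2
Reactants: 2 (5S)-5-(2-hydroxypropan-2-yl)-2-methylcyclohex-2-en-1-one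
Product: 3 (5S)-2-methyl-5-[2-(triethylsilyloxy)propan-2-yl]cyclohex-2-en-1-one
Conditions: Et3SiOTf, 2,6-lutidine, CH2Cl2, −78 → 0 °C
Reagents that add atoms: triethylsilyl triflate, CC[Si](CC)(CC)OS(=O)(=O)C(F)(F)F
Why: Silyl triflate silylation of a hindered tertiary alcohol; the ether prevents retro-aldol cleavage of the β-oxygenated aldehyde made in step 4 and hydroxyl-directed oxidation of the wrong alkene in step 17.

Step 3
Reactants: 3 (5S)-2-methyl-5-[2-(triethylsilyloxy)propan-2-yl]cyclohex-2-en-1-one
Product: 5 (5S)-6-hydroxy-2-methyl-5-[2-(triethylsilyloxy)propan-2-yl]cyclohex-2-en-1-one (C6 epimers), via lithium enolate 4 (not isolated)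
Conditions: LiN(i-Pr)2, THF, −78 °C; then 3-phenyl-2-(phenylsulfonyl)oxaziridine, −78 °C
Reagents that add atoms: 3-phenyl-2-(phenylsulfonyl)oxaziridine, O=S(=O)(c1ccccc1)N1OC1c1ccccc1; lithium diisopropylamide, CC(C)[N-]C(C)C.[Li+] (lithium of 4 only)
Why: Kinetic deprotonation at the α′ methylene gives the cross-conjugated enolate 4, which the N-sulfonyloxaziridine hydroxylates (enolate hydroxylation); the configuration of the new carbinol does not matter because this carbon becomes an aldehyde.

Step 4
Reactants: 5 (5S)-6-hydroxy-2-methyl-5-[2-(triethylsilyloxy)propan-2-yl]cyclohex-2-en-1-one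
Product: 6 methyl (2Z,5R)-5-formyl-2,6-dimethyl-6-(triethylsilyloxy)hept-2-enoate
Conditions: Pb(OAc)4, MeOH–toluene, 0 °C
Reagents that add atoms: methanol, CO
Why: Lead tetraacetate cleavage of an α-ketol in methanol; the ketone carbon leaves as the methyl ester and the carbinol carbon as the aldehyde, and the cis relation of C7 and C10 in the ring becomes the Z enoate.

Step 5
Reactants: 6 methyl (2Z,5R)-5-formyl-2,6-dimethyl-6-(triethylsilyloxy)hept-2-enoate
Product: 7 methyl (2Z,5S)-2-methyl-5-[2-(triethylsilyloxy)propan-2-yl]hepta-2,6-dienoate
Conditions: Ph3PCH3Br, KN(SiMe3)2, THF, −78 → 0 °C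
Reagents that add atoms: methyltriphenylphosphonium bromide, C[P+](c1ccccc1)(c1ccccc1)c1ccccc1.[Br-]
Why: Wittig methylenation; the unstabilised ylide reacts with the aldehyde far faster than with the enoate, and adding 6 to the ylide at low temperature is meant to keep the α-stereocentre (C6) from enolising.

Step 6
Reactants: 7 methyl (2Z,5S)-2-methyl-5-[2-(triethylsilyloxy)propan-2-yl]hepta-2,6-dienoate
Product: 8 (2Z,5S)-2-methyl-5-[2-(triethylsilyloxy)propan-2-yl]hepta-2,6-dien-1-ol
Conditions: i-Bu2AlH, CH2Cl2, −78 °C
Reagents that add atoms: none
Why: 1,2-Reduction of the unsaturated ester by the aluminium hydride gives the allylic alcohol without changing the alkene geometry.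

Step 7
Reactants: 8 (2Z,5S)-2-methyl-5-[2-(triethylsilyloxy)propan-2-yl]hepta-2,6-dien-1-ol
Product: 9 (2Z,5S)-1-bromo-2-methyl-5-[2-(triethylsilyloxy)propan-2-yl]hepta-2,6-diene
Conditions: CBr4, PPh3, CH2Cl2, −20 → 0 °C
Reagents that add atoms: carbon tetrabromide, BrC(Br)(Br)Br
Why: Appel bromination; the primary allylic alcohol is displaced by SN2 under neutral conditions, which keeps the Z geometry and the tertiary silyl ether.

Step 8
Reactants: 10 4-methyl-5,6-dihydro-2H-pyran-2-one
Product: 11 (2Z)-3-methylpent-2-ene-1,5-diol
Conditions: LiAlH4, Et2O, 0 °C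
Reagents that add atoms: none
Why: Hydride reduction of the unsaturated lactone by 1,2-addition; the Z geometry is certain because the alkene was part of the six-membered ring.

Step 9
Reactants: 11 (2Z)-3-methylpent-2-ene-1,5-diol
Product: 12 (3Z)-5-chloro-3-methylpent-3-en-1-ol
Conditions: N-chlorosuccinimide, Me2S, CH2Cl2, −20 → 0 °C
Reagents that add atoms: N-chlorosuccinimide, ClN1C(=O)CCC1=O
Why: Corey–Kim chlorination; only the allylic alkoxysulfonium ion is displaced by chloride, and the saturated primary alcohol is regenerated on work-up.

Step 10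
Reactants: 12 (3Z)-5-chloro-3-methylpent-3-en-1-ol
Product: 13 (3Z)-3-methyl-5-(phenylsulfonyl)pent-3-en-1-ol
Conditions: PhSO2Na, DMF, 20 °C
Reagents that add atoms: sodium benzenesulfinate, [Na+].[O-]S(=O)c1ccccc1
Why: SN2 displacement of the primary allylic chloride by the sulfur of the sulfinate; the non-basic nucleophile leaves the free hydroxyl and the alkene geometry alone.

Step 11
Reactants: 13 (3Z)-3-methyl-5-(phenylsulfonyl)pent-3-en-1-ol
Product: 14 (3Z)-3-methyl-5-(phenylsulfonyl)pent-3-enal
Conditions: Dess–Martin periodinane, NaHCO3, CH2Cl2, 0 °C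
Reagents that add atoms: none
Why: Dess–Martin oxidation under buffered conditions, chosen because base would move the β,γ-alkene into conjugation; the aldehyde is used at once.

Step 12
Reactants: 14 (3Z)-3-methyl-5-(phenylsulfonyl)pent-3-enal; 15 1-propynylmagnesium bromide
Product: 16 (6Z)-6-methyl-8-(phenylsulfonyl)oct-6-en-2-yn-4-ol (racemic)
Conditions: THF, −78 °C
Reagents that add atoms: none
Why: Grignard 1,2-addition; the weakly basic acetylide adds to the aldehyde faster than it enolises it or deprotonates the sulfone.

Step 13
Reactants: 16 (6Z)-6-methyl-8-(phenylsulfonyl)oct-6-en-2-yn-4-ol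
Product: 17 (6Z)-6-methyl-8-(phenylsulfonyl)oct-6-en-2-yn-4-one
Conditions: Dess–Martin periodinane, NaHCO3, CH2Cl2, 0 °C
Reagents that add atoms: none
Why: Dess–Martin oxidation of the propargylic alcohol under buffered conditions that should not enolise the doubly activated C14 methylene.

Step 14
Reactants: 17 (6Z)-6-methyl-8-(phenylsulfonyl)oct-6-en-2-yn-4-one
Product: 18 (4S,6Z)-6-methyl-8-(phenylsulfonyl)oct-6-en-2-yn-4-ol
Conditions: Ru[(S,S)-TsDPEN](p-cymene) (preformed amido complex, cat.), i-PrOH, 25 °C
Reagents that add atoms: none
Why: Noyori asymmetric transfer hydrogenation of an alkynyl ketone; the base-free complex transfers hydride and proton through a six-membered transition state that distinguishes alkynyl from alkyl, and the (S,S) catalyst is the one expected to give the S carbinol (C1 of the target) on the pattern of alkyl alkynyl ketones.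

Step 15
Reactants: 18 (4S,6Z)-6-methyl-8-(phenylsulfonyl)oct-6-en-2-yn-4-ol; 9 (2Z,5S)-1-bromo-2-methyl-5-[2-(triethylsilyloxy)propan-2-yl]hepta-2,6-diene
Product: 21 (4S,6Z,10Z,13S)-6,10-dimethyl-8-(phenylsulfonyl)-13-[2-(triethylsilyloxy)propan-2-yl]-4-(trimethylsilyloxy)pentadeca-6,10,14-trien-2-yne (C8 epimers), via dilithio dianion 19 (not isolated), via coupled lithium alkoxide 20 (not isolated)
Conditions: n-BuLi (2.1 equiv), THF, −78 °C; 9, −78 → −40 °C; then Me3SiCl, −78 → 0 °C
Reagents that add atoms: chlorotrimethylsilane, C[Si](C)(C)Cl; n-butyllithium, [Li]CCCC (lithium of 19 and 20 only)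
Why: α-Sulfonyl carbanion alkylation; dianion 19 reacts at carbon with the primary allylic bromide by SN2 to form C10–C11, and both Z alkenes are configurationally stable at this temperature. Silylating alkoxide 20 in the same flask removes an oxygen nucleophile that could attack the π-allyl intermediate of step 16.

Step 16
Reactants: 21 (4S,6Z,10Z,13S)-6,10-dimethyl-8-(phenylsulfonyl)-13-[2-(triethylsilyloxy)propan-2-yl]-4-(trimethylsilyloxy)pentadeca-6,10,14-trien-2-yne
Product: 23 (4S,6Z,10Z,13S)-6,10-dimethyl-13-[2-(triethylsilyloxy)propan-2-yl]pentadeca-6,10,14-trien-2-yn-4-ol, via desulfonylated trimethylsilyl ether 22 (not isolated)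
Conditions: Pd(dppp)Cl2 (cat.), LiEt3BH, THF, 0 °C; then K2CO3, MeOH, 0 °C
Reagents that add atoms: none
Why: Palladium-catalysed reductive desulfonylation; zerovalent palladium ionises the allylic sulfone and hydride goes to the less substituted terminus C11 of the π-allyl complex, which keeps C12=C13 in place and, by fast capture, Z. Mild methanolysis then frees the C1 hydroxyl while the tertiary triethylsilyl ether stays.

Step 17
Reactants: 23 (4S,6Z,10Z,13S)-6,10-dimethyl-13-[2-(triethylsilyloxy)propan-2-yl]pentadeca-6,10,14-trien-2-yn-4-ol
Product: 24 (2S)-1-[(2R,3S)-2-methyl-3-{(3Z,6S)-3-methyl-6-[2-(triethylsilyloxy)propan-2-yl]octa-3,7-dien-1-yl}oxiran-2-yl]pent-3-yn-2-ol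
Conditions: VO(acac)2 (cat.), t-BuOOH (decane), CH2Cl2, 0 → 20 °C
Reagents that add atoms: tert-butyl hydroperoxide, CC(C)(C)OO
Why: Vanadium-catalysed hydroxyl-directed epoxidation of a homoallylic alcohol; the vanadate ester at C1 reaches only C12=C13. A chair transition state with the propynyl group equatorial and a C14–H bond eclipsing the Z alkene (allylic 1,3-strain) should deliver oxygen syn to the C1–O bond, which is the 12S,13R epoxide.

Step 18
Reactants: 24 (2S)-1-[(2R,3S)-2-methyl-3-{(3Z,6S)-3-methyl-6-[2-(triethylsilyloxy)propan-2-yl]octa-3,7-dien-1-yl}oxiran-2-yl]pent-3-yn-2-ol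
Product: 25 the C1 triethylsilyl ether of 24 (target numbering: C1 and C15 triethylsilyl ethers, C2≡C3 alkyne, 12S,13R epoxide, vinyl on C6)
Conditions: Et3SiCl, imidazole, DMAP (cat.), CH2Cl2, 0 °C
Reagents that add atoms: chlorotriethylsilane, CC[Si](CC)(CC)Cl
Why: Silylation of the secondary alcohol with the silyl chloride and imidazole, mild enough for the epoxide; both hydroxyls now carry the same group for one final deprotection.

Step 19
Reactants: 25 the C1 triethylsilyl ether of 24
Product: 26 the C3 pinacol boronate of the C2=C3 alkene (boron on C3 trans to C1, methyl cis to C1, hydrogen on C2)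
Conditions: CuCl (cat.), PCy3 (cat.), NaOt-Bu (cat.), B2pin2, MeOH, toluene, 20 °C
Reagents that add atoms: bis(pinacolato)diboron, CC1(C)OB(OC1(C)C)B1OC(C)(C)C(C)(C)O1
Why: Copper-catalysed borylcupration–protonation (formal syn hydroboration) of the internal alkyne; boron goes to the methyl-bearing C3, the less hindered carbon and the one remote from the electron-withdrawing silyloxy carbon, and methanol protonates the C2–Cu bond with retention. Unactivated alkenes, the vinyl group included, do not react with the boryl-copper species.

Step 20
Reactants: 26 the C3 pinacol boronate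
Product: 27 the E C3 alkenyl iodide (iodine trans to C1) with the C6 vinyl group, the 12S,13R epoxide and the C1 and C15 triethylsilyl ethers
Conditions: NaOH (aq.), then I2, THF, 0 °C
Reagents that add atoms: iodine, II
Why: Base-promoted iododeboronation; iodine attacks the hydroxyboronate at the boron-bearing carbon and C–B is replaced by C–I with retention.

Step 21
Reactants: 27 the E C3 alkenyl iodide
Product: 29 (1S,2E,6R,8Z,12S,13R)-12,13-epoxy-3,9,13-trimethyl-1-(triethylsilyloxy)-6-[2-(triethylsilyloxy)propan-2-yl]cyclotetradeca-2,8-diene, via B-alkyl-9-BBN borane 28 (not isolated)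
Conditions: 9-BBN, THF, 20 °C; then Pd(dppf)Cl2 (cat.), AsPh3, Cs2CO3, DMF–THF–H2O, high dilution (slow addition of 28), 20 → 45 °C
Reagents that add atoms: 9-borabicyclo[3.3.1]nonane, [BH]1C2CCCC1CCC2 (its boron and ring carbons are in 28 only; 29 keeps one hydrogen)
Why: 9-BBN adds anti-Markovnikov to the monosubstituted C4=C5 alkene to give the primary C4 borane 28; the two trisubstituted alkenes and the iodoalkene react far more slowly, and the epoxide and silyl ethers are inert to the dialkylborane. Zerovalent palladium formed from Pd(dppf)Cl2 inserts into the C3–I bond with retention of the E geometry. Carbonate and water activate boron as a hydroxyborate, the primary alkyl group moves to palladium with AsPh3 as a labile ligand that speeds this transfer, and reductive elimination forms C3–C4. The closest known reaction type is the intramolecular B-alkyl Suzuki–Miyaura macrocyclisation. The 14-membered ring closes in this C(sp2)–C(sp3) reductive elimination from an alkyl(alkenyl)palladium chelate, and high dilution favours it over chain growth. No stereocentre is formed: C1, C6, C12 and C13 arrive fixed and the alkene geometry is that of the iodide. The step needs chemoselective hydroboration, secured by the single terminal alkene in 27, and reductive elimination ahead of β-hydride loss from the C4–Pd species, for which the wide bite angle of dppf is chosen.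

Step 22
Reactants: 29 the bis(triethylsilyl) macrocycle
Product: 30 (1S,2E,6R,8Z,12S,13R)-12,13-epoxy-6-(2-hydroxypropan-2-yl)-3,9,13-trimethylcyclotetradeca-2,8-dien-1-ol
Conditions: Bu4NF, THF, 0 → 20 °C
Reagents that add atoms: none
Why: Fluoride cleavage of both triethylsilyl ethers; the epoxide, the alkenes and the ring are inert to fluoride at this temperature.

Step 23
Reactants: 30 the macrocyclic diol
Product: 31 (1S,2E,6R,8Z,12S,13R)-12,13-epoxy-6-(2-hydroxypropan-2-yl)-3,9,13-trimethylcyclotetradeca-2,8-dien-1-yl acetate (target)
Conditions: Ac2O, pyridine, DMAP (cat.), CH2Cl2, 0 °C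
Reagents that add atoms: acetic anhydride, CC(=O)OC(C)=O
Why: Acylation with nucleophilic catalysis; the secondary allylic hydroxyl reacts at 0 °C and the tertiary hydroxyl does not, so the monoacetate should result.

## Compound list

1 | (S)-(+)-carvone | CC1=CC[C@@H](CC1=O)C(C)=C | starting material
2 | (5S)-5-(2-hydroxypropan-2-yl)-2-methylcyclohex-2-en-1-one | CC1=CC[C@@H](CC1=O)C(C)(C)O | intermediate
3 | (5S)-2-methyl-5-[2-(triethylsilyloxy)propan-2-yl]cyclohex-2-en-1-one | CC1=CC[C@@H](CC1=O)C(C)(C)O[Si](CC)(CC)CC | intermediate
4 | lithium (3S)-6-methyl-3-[2-(triethylsilyloxy)propan-2-yl]cyclohexa-1,5-dien-1-olate (α′-enolate of 3, not isolated) | CC1=CC[C@@H](C=C1[O-])C(C)(C)O[Si](CC)(CC)CC.[Li+] | intermediate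
5 | (5S)-6-hydroxy-2-methyl-5-[2-(triethylsilyloxy)propan-2-yl]cyclohex-2-en-1-one (C6 epimers) | CC1=CC[C@@H](C(O)C1=O)C(C)(C)O[Si](CC)(CC)CC | intermediate
6 | methyl (2Z,5R)-5-formyl-2,6-dimethyl-6-(triethylsilyloxy)hept-2-enoate | COC(=O)/C(C)=C\C[C@@H](C=O)C(C)(C)O[Si](CC)(CC)CC | intermediate
7 | methyl (2Z,5S)-2-methyl-5-[2-(triethylsilyloxy)propan-2-yl]hepta-2,6-dienoate | COC(=O)/C(C)=C\C[C@@H](C=C)C(C)(C)O[Si](CC)(CC)CC | intermediate
8 | (2Z,5S)-2-methyl-5-[2-(triethylsilyloxy)propan-2-yl]hepta-2,6-dien-1-ol | OC/C(C)=C\C[C@@H](C=C)C(C)(C)O[Si](CC)(CC)CC | intermediate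
9 | (2Z,5S)-1-bromo-2-methyl-5-[2-(triethylsilyloxy)propan-2-yl]hepta-2,6-diene | BrC/C(C)=C\C[C@@H](C=C)C(C)(C)O[Si](CC)(CC)CC | intermediate
10 | 4-methyl-5,6-dihydro-2H-pyran-2-one | CC1=CC(=O)OCC1 | starting material
11 | (2Z)-3-methylpent-2-ene-1,5-diol | OC/C=C(/C)CCO | intermediate
12 | (3Z)-5-chloro-3-methylpent-3-en-1-ol | ClC/C=C(/C)CCO | intermediate
13 | (3Z)-3-methyl-5-(phenylsulfonyl)pent-3-en-1-ol | OCC/C(C)=C\CS(=O)(=O)c1ccccc1 | intermediate
14 | (3Z)-3-methyl-5-(phenylsulfonyl)pent-3-enal | O=CC/C(C)=C\CS(=O)(=O)c1ccccc1 | intermediate
15 | 1-propynylmagnesium bromide | CC#C[Mg]Br | starting material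
16 | (6Z)-6-methyl-8-(phenylsulfonyl)oct-6-en-2-yn-4-ol (racemic) | CC#CC(O)C/C(C)=C\CS(=O)(=O)c1ccccc1 | intermediate
17 | (6Z)-6-methyl-8-(phenylsulfonyl)oct-6-en-2-yn-4-one | CC#CC(=O)C/C(C)=C\CS(=O)(=O)c1ccccc1 | intermediate
18 | (4S,6Z)-6-methyl-8-(phenylsulfonyl)oct-6-en-2-yn-4-ol | CC#C[C@@H](O)C/C(C)=C\CS(=O)(=O)c1ccccc1 | intermediate
19 | dilithium salt of 18 (alkoxide at the carbinol, carbanion α to sulfur; not isolated) | CC#C[C@@H]([O-])C/C(C)=C\[CH-]S(=O)(=O)c1ccccc1.[Li+].[Li+] | intermediate
20 | lithium alkoxide of the C10–C11 coupled hydroxy sulfone (epimers at the sulfone carbon; not isolated) | C=C[C@@H](C(C)(C)O[Si](CC)(CC)CC)C/C=C(/C)CC(S(=O)(=O)c1ccccc1)/C=C(/C)C[C@H]([O-])C#CC.[Li+] | intermediate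
21 | (4S,6Z,10Z,13S)-6,10-dimethyl-8-(phenylsulfonyl)-13-[2-(triethylsilyloxy)propan-2-yl]-4-(trimethylsilyloxy)pentadeca-6,10,14-trien-2-yne (C8 epimers) | C=C[C@@H](C(C)(C)O[Si](CC)(CC)CC)C/C=C(/C)CC(S(=O)(=O)c1ccccc1)/C=C(/C)C[C@H](O[Si](C)(C)C)C#CC | intermediate
22 | (4S,6Z,10Z,13S)-6,10-dimethyl-13-[2-(triethylsilyloxy)propan-2-yl]-4-(trimethylsilyloxy)pentadeca-6,10,14-trien-2-yne (not isolated) | C=C[C@@H](C(C)(C)O[Si](CC)(CC)CC)C/C=C(/C)CC/C=C(/C)C[C@H](O[Si](C)(C)C)C#CC | intermediate
23 | (4S,6Z,10Z,13S)-6,10-dimethyl-13-[2-(triethylsilyloxy)propan-2-yl]pentadeca-6,10,14-trien-2-yn-4-ol | C=C[C@@H](C(C)(C)O[Si](CC)(CC)CC)C/C=C(/C)CC/C=C(/C)C[C@H](O)C#CC | intermediate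
24 | (2S)-1-[(2R,3S)-2-methyl-3-{(3Z,6S)-3-methyl-6-[2-(triethylsilyloxy)propan-2-yl]octa-3,7-dien-1-yl}oxiran-2-yl]pent-3-yn-2-ol | C=C[C@@H](C(C)(C)O[Si](CC)(CC)CC)C/C=C(/C)CC[C@@H]1O[C@]1(C)C[C@H](O)C#CC | intermediate
25 | triethylsilyl ether of 24 at the propargylic hydroxyl (C1 of the target) | C=C[C@@H](C(C)(C)O[Si](CC)(CC)CC)C/C=C(/C)CC[C@@H]1O[C@]1(C)C[C@H](O[Si](CC)(CC)CC)C#CC | intermediate
26 | alkenyl pinacol boronate from 25: C2=C3 alkene, boron on C3 trans to C1, methyl cis to C1 | C=C[C@@H](C(C)(C)O[Si](CC)(CC)CC)C/C=C(/C)CC[C@@H]1O[C@]1(C)C[C@H](O[Si](CC)(CC)CC)/C=C(\C)B1OC(C)(C)C(C)(C)O1 | intermediate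
27 | E C3 alkenyl iodide (iodine trans to C1) with C6 vinyl group, 12S,13R epoxide, C1 and C15 triethylsilyl ethers | C=C[C@@H](C(C)(C)O[Si](CC)(CC)CC)C/C=C(/C)CC[C@@H]1O[C@]1(C)C[C@H](O[Si](CC)(CC)CC)/C=C(\C)I | intermediate
28 | B-alkyl-9-BBN borane from 27, boron on C4 (not isolated) | B1(CC[C@@H](C(C)(C)O[Si](CC)(CC)CC)C/C=C(/C)CC[C@@H]3O[C@]3(C)C[C@H](O[Si](CC)(CC)CC)/C=C(\C)I)C2CCCC1CCC2 | intermediate
29 | (1S,2E,6R,8Z,12S,13R)-12,13-epoxy-3,9,13-trimethyl-1-(triethylsilyloxy)-6-[2-(triethylsilyloxy)propan-2-yl]cyclotetradeca-2,8-diene | CC[Si](CC)(CC)O[C@@H]1/C=C(\C)CC[C@@H](C(C)(C)O[Si](CC)(CC)CC)C/C=C(/C)CC[C@@H]2O[C@]2(C)C1 | intermediate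
30 | (1S,2E,6R,8Z,12S,13R)-12,13-epoxy-6-(2-hydroxypropan-2-yl)-3,9,13-trimethylcyclotetradeca-2,8-dien-1-ol | O[C@@H]1/C=C(\C)CC[C@@H](C(C)(C)O)C/C=C(/C)CC[C@@H]2O[C@]2(C)C1 | intermediate
31 | (1S,2E,6R,8Z,12S,13R)-12,13-epoxy-6-(2-hydroxypropan-2-yl)-3,9,13-trimethylcyclotetradeca-2,8-dien-1-yl acetate | CC(=O)O[C@@H]1/C=C(\C)CC[C@@H](C(C)(C)O)C/C=C(/C)CC[C@@H]2O[C@]2(C)C1 | target

## Step count and least certain steps

Total: 23 steps. Longest linear sequence: 16 steps (steps 1–7 and 15–23 from 1; the branch from 10, steps 8–14 and 15–23, is equally long).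

**Step 21 (key step).** The most likely failure is chain growth or loss of the alkylboron partner: intermolecular coupling competes with closure of a 14-membered ring, and slow transmetalation of the hindered, β-branched C4 borane gives time for protodeboronation or β-hydride elimination. The fallback keeps the C3–C4 bond but changes the organometallic. It sets out from 27. Hydroboration with 9-BBN and oxidative work-up (NaBO3) gives the C4 primary alcohol F1. I2, PPh3 and imidazole convert it into the primary iodide F2. Zinc insertion (Zn, LiCl, THF) into the alkyl C–I bond, which should be faster than into the alkenyl C–I bond, gives the alkylzinc iodide F3. Zerovalent palladium then closes the ring by intramolecular Negishi coupling under high dilution, returning to 29.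

**Step 19.** The most likely failure is sluggish or misdirected borylcupration: the alkyne is dialkyl-substituted and flanked by a silyloxy carbon, so addition may be slow, some boron may go to C2, or the C2–copper intermediate may expel the silyloxy group and give an allene. The fallback sets out from 25 and uses a sterically governed hydrometalation. Syn hydrozirconation with Cp2Zr(H)Cl puts zirconium on the less hindered C3 to give the alkenylzirconocene chloride F4, which I2 converts with retention into 27, bypassing 26. Its own hazard is competing addition to the vinyl group, limited by the branching next to that alkene and by using close to one equivalent of hydride.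

**Step 17.** The most likely failure is poor facial selectivity, or slow oxygen transfer that lets the vanadium peroxide oxidise the propargylic alcohol instead. The directing alcohol is homoallylic, and the preference rests on an equatorial propynyl group, which is small. The fallback sets out from 23 and builds the same syn relation through a ring. Boc2O and DMAP give the tert-butyl carbonate F5. IBr at low temperature induces iodocarbonate cyclisation to the six-membered cyclic carbonate F6, with the C13–O bond syn to C1–O and iodine on C12. K2CO3 in MeOH removes the carbonate and closes the epoxide with inversion at C12, returning to 24.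

**Step 14 (with the ynone from step 13).** The most likely failure is migration of the C12=C13 bond into conjugation with the ynone: the C14 methylene of 17 is flanked by the ketone and the alkene, and traces of base or silica would erase the Z geometry before or during reduction. The fallback sets out from 14 and avoids the ynone. Catalytic enantioselective addition of the zinc acetylide of propyne (Me2Zn, a chiral ProPhenol-type amino-alcohol ligand chosen for the S carbinol) gives 18 directly, so 16 and 17 are never made and no new compound arises (F0).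

## Further compounds

F1 | step 21 | C4 primary alcohol from hydroboration–oxidation of 27 (C3 iodide, epoxide and both silyl ethers retained) | OCC[C@@H](C(C)(C)O[Si](CC)(CC)CC)C/C=C(/C)CC[C@@H]1O[C@]1(C)C[C@H](O[Si](CC)(CC)CC)/C=C(\C)I
F2 | step 21 | C4 primary iodide corresponding to F1 | ICC[C@@H](C(C)(C)O[Si](CC)(CC)CC)C/C=C(/C)CC[C@@H]1O[C@]1(C)C[C@H](O[Si](CC)(CC)CC)/C=C(\C)I
F3 | step 21 | C4 alkylzinc iodide from F2 | I[Zn]CC[C@@H](C(C)(C)O[Si](CC)(CC)CC)C/C=C(/C)CC[C@@H]1O[C@]1(C)C[C@H](O[Si](CC)(CC)CC)/C=C(\C)I
F4 | step 19 | C3 alkenylzirconocene chloride from 25 (zirconium trans to C1) | C=C[C@@H](C(C)(C)O[Si](CC)(CC)CC)C/C=C(/C)CC[C@@H]1O[C@]1(C)C[C@H](O[Si](CC)(CC)CC)/C=C(\C)[Zr](Cl)(C1C=CC=C1)C1C=CC=C1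
F5 | step 17 | tert-butyl carbonate of 23 at the C1 hydroxyl | C=C[C@@H](C(C)(C)O[Si](CC)(CC)CC)C/C=C(/C)CC/C=C(/C)C[C@H](OC(=O)OC(C)(C)C)C#CC
F6 | step 17 | six-membered cyclic carbonate bridging C1 and C13 with iodine on C12 | C=C[C@@H](C(C)(C)O[Si](CC)(CC)CC)C/C=C(/C)CC[C@@H](I)[C@@]1(C)C[C@@H](C#CC)OC(=O)O1
F0 | step 14 | none | none
A1 | alternative 1 | 14-membered cycloalkyne (C2≡C3) with C1 p-methoxybenzyl ether, C15 triethylsilyl ether and both Z alkenes | COc1ccc(CO[C@@H]2C#CCC[C@@H](C(C)(C)O[Si](CC)(CC)CC)C/C=C(/C)CC/C=C(/C)C2)cc1
A2 | alternative 2 | macrocyclic C5 phenyl sulfone (C5 epimers) with C1 tert-butyldimethylsilyl ether, C15 triethylsilyl ether and the 12,13-epoxide | CC(C)(C)[Si](C)(C)O[C@@H]1/C=C(\C)CC(S(=O)(=O)c3ccccc3)[C@@H](C(C)(C)O[Si](CC)(CC)CC)C/C=C(/C)CC[C@@H]2O[C@]2(C)C1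
A3 | alternative 3 | macrocyclic Z,Z-dienyl propargylic alcohol (C1 epimers) with C15 triethylsilyl ether | OC1C#CCC[C@@H](C(C)(C)O[Si](CC)(CC)CC)C/C=C(/C)CC/C=C(/C)C1
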